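**Strategy.** Ring A (cyclohexenone C1–C6: C1 ketone, C4 acetoxy carbon, spiro C6 shared with lactone ring B) is disconnected at the C2=C3 olefin, which sits between the C1 carbonyl and the oxygenated C4: the retron of an enone/allylic-alcohol ring-closing metathesis. The key step closes ring A on a diene that already carries ring B, the complete side chain and all three stereocentres. This diene is unmasked from a spiro bis-lactone in which C1 and the C4 oxygen are tied as a γ-lactone; that temporary ring is the template for an anti aldol (C9) and a chelate-controlled alkylation (C6) and is opened by vinyl addition. A closing Mitsunobu acetylation inverts C4.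

Key step: step 9

Remark: atom labels are ring A = C1 (ketone), C2, C3, C4 (acetoxy carbon), C5, C6 (spiro carbon); ring B = C6, C7, C8 (lactone carbonyl), O, C9 (carbinol carbon); side chain = C10–C15. Geraniol and (R)-5-(hydroxymethyl)dihydrofuran-2(3H)-one are assumed to be commercial.

**Step 1**
Reactants: 1 geraniol
Product: 3 (2E,5E)-3,7-dimethylocta-2,5-diene-1,7-diol, via allylic hydroperoxide 2 (not isolated)
Conditions: O2, tetraphenylporphyrin (cat.), hν (visible), CH2Cl2, 0 °C; then PPh3, 0 → 23 °C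
Reagents that add atoms: dioxygen, O=O
Why: Schenck ene reaction: singlet oxygen attacks the electron-rich 6,7-trisubstituted olefin (the 2,3-olefin is deactivated by the allylic hydroxyl), abstracts a C5 hydrogen and gives the tertiary allylic hydroperoxide with a new (5E)-olefin, which PPh3 reduces to the alcohol; the secondary allylic regioisomer from methyl-hydrogen abstraction is expected as a co-product and is removed by chromatography.

**Step 2**
Reactants: 3 (2E,5E)-3,7-dimethylocta-2,5-diene-1,7-diol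
Product: 4 (2E,5E)-7-hydroxy-3,7-dimethylocta-2,5-dienal
Conditions: MnO2, CH2Cl2, 23 °C
Reagents that add atoms: none
Why: MnO2 oxidation is selective for the primary allylic alcohol, leaves the tertiary alcohol and the skipped diene untouched and keeps the (2E) geometry.

**Step 3**
Reactants: 4 (2E,5E)-7-hydroxy-3,7-dimethylocta-2,5-dienal
Product: 5 (2E,5E)-3,7-dimethyl-7-(trimethylsilyloxy)octa-2,5-dienal
Conditions: 1-(trimethylsilyl)imidazole, CH2Cl2, 23 °C
Reagents that add atoms: 1-(trimethylsilyl)imidazole, C[Si](C)(C)n1ccnc1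
Why: Silyl transfer caps the tertiary alcohol, the only acidic proton that would quench the lactone enolate of step 6, as a base-stable TMS ether that mild acid removes in step 7.

**Step 4**
Reactants: 6 (R)-5-(hydroxymethyl)dihydrofuran-2(3H)-one
Product: 7 (R)-5-oxotetrahydrofuran-2-carbaldehyde
Conditions: Dess–Martin periodinane, CH2Cl2, 0 → 23 °C
Reagents that add atoms: none
Why: Dess–Martin oxidation gives the aldehyde under neutral conditions that should not epimerise the adjacent lactone stereocentre; the crude aldehyde is used directly.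

**Step 5**
Reactants: 7 (R)-5-oxotetrahydrofuran-2-carbaldehyde
Product: 8 (R)-5-vinyldihydrofuran-2(3H)-one
Conditions: Ph3PCH3Br, KN(SiMe3)2, THF, 0 °C; then 7, −78 → 0 °C
Reagents that add atoms: methyltriphenylphosphonium bromide, C[P+](c1ccccc1)(c1ccccc1)c1ccccc1.[Br-]
Why: Wittig methylenation with the non-stabilised ylide at low temperature is faster at the aldehyde than at the lactone carbonyl and does not touch the stereocentre, so the (R) configuration (future C4) is carried over from 6.

**Step 6**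
Reactants: 8 (R)-5-vinyldihydrofuran-2(3H)-one and 5 (2E,5E)-3,7-dimethyl-7-(trimethylsilyloxy)octa-2,5-dienal
Product: 9 (3R,5R)-3-[(1R,2E,5E)-1-hydroxy-3,7-dimethyl-7-(trimethylsilyloxy)octa-2,5-dien-1-yl]-5-vinyldihydrofuran-2(3H)-one
Conditions: LiN(iPr)2, THF, −78 °C; then 5, −78 °C; AcOH
Reagents that add atoms: none
Why: Lithium-enolate aldol addition: the lactone ring fixes the E(O) enolate geometry, so a closed Zimmerman–Traxler chair with the dienyl group of 5 equatorial should give the anti adduct, and 5 approaches the enolate carbon C6 on the ring face opposite the C4 vinyl group, which together set C9 as (R) relative to C4; 1,2-addition to the enal is kinetically preferred at −78 °C.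

**Step 7**
Reactants: 9 (3R,5R)-3-[(1R,2E,5E)-1-hydroxy-3,7-dimethyl-7-(trimethylsilyloxy)octa-2,5-dien-1-yl]-5-vinyldihydrofuran-2(3H)-one
Product: 12 (3R,5R,6R)-6-[(1E,4E)-6-hydroxy-2,6-dimethylhepta-1,4-dien-1-yl]-3-vinyl-2,7-dioxaspiro[4.4]nonane-1,8-dione, via alkylated hydroxy ester 10 (not isolated), via silyl bis-lactone 11 (not isolated)
Conditions: LiN(iPr)2 (2.3 equiv), THF–DMPU, −78 → −40 °C; BrCH2CO2Me, −78 → 0 °C; AcOH; then PPTS (cat.), MeOH, 23 °C
Reagents that add atoms: methyl bromoacetate, COC(=O)CBr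
Why: Fráter–Seebach alkylation: in the lithium-chelated alkoxide–enolate dianion of 9 the bromoacetate attacks C6 anti to the dienyl substituent on C9, which is also the face trans to the C4 vinyl group (matched control), so the quaternary centre C6 should form with C7 anti to the C9 oxygen; the C9 alkoxide then closes ring B on the methyl ester (10 to 11) and PPTS in MeOH removes the TMS ether.

**Step 8**
Reactants: 12 (3R,5R,6R)-6-[(1E,4E)-6-hydroxy-2,6-dimethylhepta-1,4-dien-1-yl]-3-vinyl-2,7-dioxaspiro[4.4]nonane-1,8-dione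
Product: 14 (4R,5R)-4-acryloyl-4-[(2R)-2-hydroxybut-3-en-1-yl]-5-[(1E,4E)-6-hydroxy-2,6-dimethylhepta-1,4-dien-1-yl]dihydrofuran-2(3H)-one, via vinyl lactol 13 (not isolated)
Conditions: LiN(iPr)2 (2.1 equiv), THF, −78 °C; CH2=CHMgBr, −78 → −40 °C; AcOH, −78 °C
Reagents that add atoms: vinylmagnesium bromide, C=C[Mg]Br
Why: Organometallic addition to a lactone with in situ enolate protection: LiN(iPr)2 converts the only enolisable acyl group of 12 (ring B lactone, C7 H2) into its lithium enolate and the tertiary alcohol into its alkoxide, which shields C8, so that CH2=CHMgBr should add only to the non-enolisable lactone carbonyl C1; the tetrahedral lactolate persists at low temperature and blocks a second addition, and on protonation lactol 13 opens to the γ-hydroxy vinyl ketone 14 with no change at C4, C6 or C9.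

**Step 9**
Reactants: 14 (4R,5R)-4-acryloyl-4-[(2R)-2-hydroxybut-3-en-1-yl]-5-[(1E,4E)-6-hydroxy-2,6-dimethylhepta-1,4-dien-1-yl]dihydrofuran-2(3H)-one
Product: 15 (1R,5R,9R)-9-hydroxy-1-[(1E,4E)-6-hydroxy-2,6-dimethylhepta-1,4-dien-1-yl]-2-oxaspiro[4.5]dec-7-ene-3,6-dione
Conditions: second-generation Grubbs catalyst (5 mol %), CH2Cl2 (0.005 M), 40 °C
Reagents that add atoms: none
Why: Ring-closing olefin metathesis: the ruthenium alkylidene first engages the unhindered vinyl group of the C4 allylic alcohol (hydroxyl-assisted), then forms a ruthenacyclobutane with the acryloyl C2=CH2 and cycloreverts to release ethylene and form the C2=C3 bond. The closest known reaction type is the metathesis ring closure of acryloyl or acrylate dienes onto allylic alcohols to give γ-hydroxy cycloalkenones and unsaturated lactones. Ring A is closed as a six-membered carbocycle whose olefin is necessarily cis; ring B and the side chain are spectators. No stereocentre is created: C4, C6 and C9 come from steps 4–7 and cannot epimerise under the neutral conditions (C6 is quaternary). The step needs chemoselectivity for the two monosubstituted olefins over the trisubstituted C10=C11 olefin (which could close an alternative six-membered ring from the C3 carbene) and the C13=C14 olefin; this is secured by the much lower metathesis reactivity of trisubstituted olefins and of a 1,2-disubstituted olefin flanked by the fully substituted carbinol carbon C15, and by high dilution, which suppresses dimerisation. Lactol 13 is in equilibrium with 14 and drains through the open form as ring closure proceeds.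

**Step 10**
Reactants: 15 (1R,5R,9R)-9-hydroxy-1-[(1E,4E)-6-hydroxy-2,6-dimethylhepta-1,4-dien-1-yl]-2-oxaspiro[4.5]dec-7-ene-3,6-dione
Product: 16 (1R,5R,9S)-1-[(1E,4E)-6-hydroxy-2,6-dimethylhepta-1,4-dien-1-yl]-3,6-dioxo-2-oxaspiro[4.5]dec-7-en-9-yl acetate
Conditions: AcOH, PPh3, DIAD, THF, 0 °C
Reagents that add atoms: acetic acid, CC(=O)O
Why: Mitsunobu esterification: the secondary allylic C4 alcohol is activated as its oxyphosphonium salt and displaced by acetate with inversion (R to S), the tertiary alcohol being inert, so the acetate is installed and C4 is corrected in one operation.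

**Compound list**
1 | geraniol, (2E)-3,7-dimethylocta-2,6-dien-1-ol | CC(C)=CCC/C(C)=C/CO | starting material
2 | (2E,5E)-7-hydroperoxy-3,7-dimethylocta-2,5-dien-1-ol | OC/C=C(\C)C/C=C/C(C)(C)OO | intermediate
3 | (2E,5E)-3,7-dimethylocta-2,5-diene-1,7-diol | OC/C=C(\C)C/C=C/C(C)(C)O | intermediate
4 | (2E,5E)-7-hydroxy-3,7-dimethylocta-2,5-dienal | O=C/C=C(\C)C/C=C/C(C)(C)O | intermediate
5 | (2E,5E)-3,7-dimethyl-7-(trimethylsilyloxy)octa-2,5-dienal | O=C/C=C(\C)C/C=C/C(C)(C)O[Si](C)(C)C | intermediate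
6 | (R)-5-(hydroxymethyl)dihydrofuran-2(3H)-one | OC[C@H]1CCC(=O)O1 | starting material
7 | (R)-5-oxotetrahydrofuran-2-carbaldehyde | O=C[C@H]1CCC(=O)O1 | intermediate
8 | (R)-5-vinyldihydrofuran-2(3H)-one | C=C[C@H]1CCC(=O)O1 | intermediate
9 | (3R,5R)-3-[(1R,2E,5E)-1-hydroxy-3,7-dimethyl-7-(trimethylsilyloxy)octa-2,5-dien-1-yl]-5-vinyldihydrofuran-2(3H)-one | C=C[C@H]1C[C@H]([C@H](O)/C=C(\C)C/C=C/C(C)(C)O[Si](C)(C)C)C(=O)O1 | intermediate
10 | methyl 2-[(3R,5R)-3-[(1R,2E,5E)-1-hydroxy-3,7-dimethyl-7-(trimethylsilyloxy)octa-2,5-dien-1-yl]-2-oxo-5-vinyltetrahydrofuran-3-yl]acetate | C=C[C@H]1C[C@]([C@H](O)/C=C(\C)C/C=C/C(C)(C)O[Si](C)(C)C)(CC(=O)OC)C(=O)O1 | intermediate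
11 | (3R,5R,6R)-6-[(1E,4E)-2,6-dimethyl-6-(trimethylsilyloxy)hepta-1,4-dien-1-yl]-3-vinyl-2,7-dioxaspiro[4.4]nonane-1,8-dione | C=C[C@H]1C[C@]2(CC(=O)O[C@@H]2/C=C(\C)C/C=C/C(C)(C)O[Si](C)(C)C)C(=O)O1 | intermediate
12 | (3R,5R,6R)-6-[(1E,4E)-6-hydroxy-2,6-dimethylhepta-1,4-dien-1-yl]-3-vinyl-2,7-dioxaspiro[4.4]nonane-1,8-dione | C=C[C@H]1C[C@]2(CC(=O)O[C@@H]2/C=C(\C)C/C=C/C(C)(C)O)C(=O)O1 | intermediate
13 | (3R,5R,6R)-1-hydroxy-6-[(1E,4E)-6-hydroxy-2,6-dimethylhepta-1,4-dien-1-yl]-1,3-divinyl-2,7-dioxaspiro[4.4]nonan-8-one (lactol, both configurations at the hemiketal carbon) | C=C[C@H]1C[C@]2(CC(=O)O[C@@H]2/C=C(\C)C/C=C/C(C)(C)O)C(O)(C=C)O1 | intermediate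
14 | (4R,5R)-4-acryloyl-4-[(2R)-2-hydroxybut-3-en-1-yl]-5-[(1E,4E)-6-hydroxy-2,6-dimethylhepta-1,4-dien-1-yl]dihydrofuran-2(3H)-one | C=C[C@H](O)C[C@]1(CC(=O)O[C@@H]1/C=C(\C)C/C=C/C(C)(C)O)C(=O)C=C | intermediate
15 | (1R,5R,9R)-9-hydroxy-1-[(1E,4E)-6-hydroxy-2,6-dimethylhepta-1,4-dien-1-yl]-2-oxaspiro[4.5]dec-7-ene-3,6-dione | O[C@H]1C=CC(=O)[C@@]2(CC(=O)O[C@@H]2/C=C(\C)C/C=C/C(C)(C)O)C1 | intermediate
16 | (+)-miliusane XVII, (1R,5R,9S)-1-[(1E,4E)-6-hydroxy-2,6-dimethylhepta-1,4-dien-1-yl]-3,6-dioxo-2-oxaspiro[4.5]dec-7-en-9-yl acetate | CC(=O)O[C@@H]1C=CC(=O)[C@@]2(CC(=O)O[C@@H]2/C=C(\C)C/C=C/C(C)(C)O)C1 | target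

**Step count**
Total step count: 10.
Longest linear sequence: 8 steps (steps 1, 2, 3, 6, 7, 8, 9, 10); steps 4 and 5 form the second branch, which joins at step 6.

**Steps most likely to fail**

1. Step 8 (chemoselective vinyl addition). What may go wrong: incomplete enolisation of ring B leaves its less hindered carbonyl C8 open to attack, or the hindered carbonyl C1 reacts only after the lactolate has begun to collapse, so that a second vinyl group adds. Fallback, from 9 and back at 15: the dianion of 9 is alkylated with tert-butyl bromoacetate and the alkoxide is capped in the same flask with Et3SiOSO2CF3 to give the silyl ether tert-butyl ester F1, whose allylic γ-lactone is the only reactive acyl group. CH2=CHMgBr at −78 °C opens it to the hydroxy vinyl ketone F2. Ring-closing metathesis with the second-generation Grubbs catalyst gives the cyclohexenone F3. HF·pyridine and then catalytic TsOH·H2O remove both silyl ethers and close ring B from the tert-butyl ester, which gives 15.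

2. Step 6 (aldol addition). What may go wrong: poor simple diastereoselection at C9, with open or boat transition states competing with the chair, so that much of the syn adduct forms. Fallback, from 8 and 5 and back at 9: the syn adduct, the C9 epimer F4, is separated and inverted by a Mitsunobu reaction with 4-nitrobenzoic acid (PPh3, DIAD) to the 4-nitrobenzoate F5, which K2CO3 in MeOH at 0 °C cleaves to 9.

3. Step 7 (quaternary centre). What may go wrong: retro-aldol fragmentation of the dianion, or alkylation on the alkoxide oxygen in competition with alkylation on carbon. Fallback, from 9 and back at 12: 9 is silylated (Et3SiOSO2CF3, 2,6-lutidine) to the bis-silyl ether F6. Its mono-enolate (LiN(iPr)2) is alkylated with methyl bromoacetate trans to the C4 vinyl group, now under control of the ring alone, to the ester F7. HF·pyridine removes both silyl groups and the freed C9 hydroxyl lactonises onto the methyl ester to give 12.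

**Further compounds**
F1 | step 8 | tert-butyl 2-[(3R,5R)-3-[(1R,2E,5E)-3,7-dimethyl-1-(triethylsilyloxy)-7-(trimethylsilyloxy)octa-2,5-dien-1-yl]-2-oxo-5-vinyltetrahydrofuran-3-yl]acetate | C=C[C@H]1C[C@]([C@H](O[Si](CC)(CC)CC)/C=C(\C)C/C=C/C(C)(C)O[Si](C)(C)C)(CC(=O)OC(C)(C)C)C(=O)O1
F2 | step 8 | tert-butyl (3R)-3-[(2R)-2-hydroxybut-3-en-1-yl]-3-[(1R,2E,5E)-3,7-dimethyl-1-(triethylsilyloxy)-7-(trimethylsilyloxy)octa-2,5-dien-1-yl]-4-oxohex-5-enoate | C=C[C@H](O)C[C@]([C@H](O[Si](CC)(CC)CC)/C=C(\C)C/C=C/C(C)(C)O[Si](C)(C)C)(CC(=O)OC(C)(C)C)C(=O)C=C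
F3 | step 8 | tert-butyl 2-[(1R,5R)-1-[(1R,2E,5E)-3,7-dimethyl-1-(triethylsilyloxy)-7-(trimethylsilyloxy)octa-2,5-dien-1-yl]-5-hydroxy-2-oxocyclohex-3-en-1-yl]acetate | O[C@H]1C=CC(=O)[C@](CC(=O)OC(C)(C)C)([C@H](O[Si](CC)(CC)CC)/C=C(\C)C/C=C/C(C)(C)O[Si](C)(C)C)C1
F4 | step 6 | (3R,5R)-3-[(1S,2E,5E)-1-hydroxy-3,7-dimethyl-7-(trimethylsilyloxy)octa-2,5-dien-1-yl]-5-vinyldihydrofuran-2(3H)-one | C=C[C@H]1C[C@H]([C@@H](O)/C=C(\C)C/C=C/C(C)(C)O[Si](C)(C)C)C(=O)O1
F5 | step 6 | (1R,2E,5E)-3,7-dimethyl-1-[(3R,5R)-2-oxo-5-vinyltetrahydrofuran-3-yl]-7-(trimethylsilyloxy)octa-2,5-dien-1-yl 4-nitrobenzoate | C=C[C@H]1C[C@H]([C@H](OC(=O)c2ccc(cc2)[N+](=O)[O-])/C=C(\C)C/C=C/C(C)(C)O[Si](C)(C)C)C(=O)O1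
F6 | step 7 | (3R,5R)-3-[(1R,2E,5E)-3,7-dimethyl-1-(triethylsilyloxy)-7-(trimethylsilyloxy)octa-2,5-dien-1-yl]-5-vinyldihydrofuran-2(3H)-one | C=C[C@H]1C[C@H]([C@H](O[Si](CC)(CC)CC)/C=C(\C)C/C=C/C(C)(C)O[Si](C)(C)C)C(=O)O1
F7 | step 7 | methyl 2-[(3R,5R)-3-[(1R,2E,5E)-3,7-dimethyl-1-(triethylsilyloxy)-7-(trimethylsilyloxy)octa-2,5-dien-1-yl]-2-oxo-5-vinyltetrahydrofuran-3-yl]acetate | C=C[C@H]1C[C@]([C@H](O[Si](CC)(CC)CC)/C=C(\C)C/C=C/C(C)(C)O[Si](C)(C)C)(CC(=O)OC)C(=O)O1
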